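**Assumption (numbering):** phakellstatin numbering is used throughout: pyrrole N1, C2(Br), C3(Br), C4(H), C5; aminal CH = C6; N7; C8(=O); N9; quaternary aminal = C10; pyrrolidine C11–C13; N14; C15(=O). The target SMILES is (6S,10R).

## Retrosynthetic overview

1. Target ⇐ 12‑silyloxy analogue: an oxygen at C12, taken from trans‑4‑hydroxy‑L‑proline, is a removable stereocontrol element (Barton–McCombie deoxygenation last).
2. Imidazolidinone ring D ⇐ cis‑diamination (three‑component annulation) of a tricyclic enamide (C6=C10) with two molecules of EtO2C‑NH‑OTs, anti to the C12 silyl ether; this sets C6 and C10 together.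
3. Enamide ⇐ dehydration of the cyclic hemiaminal formed when the N‑acyl prolinal is trapped by the pyrrole N–H (pyrazinone ring B).
4. Amide ⇐ trans‑4‑hydroxy‑L‑proline methyl ester + 4,5‑dibromo‑2‑(trichloroacetyl)pyrrole.
5. Ring order: A (pyrrole) and C (pyrrolidine) purchased → B (pyrazinone) → D (cyclic urea).

## Route

**Step 1**
Reactants: 1, 2,2,2‑trichloro‑1‑(4,5‑dibromo‑1H‑pyrrol‑2‑yl)ethanone; 2, methyl (2S,4R)‑4‑hydroxypyrrolidine‑2‑carboxylate hydrochloride
Product: 3, methyl (2S,4R)‑1‑(4,5‑dibromo‑1H‑pyrrole‑2‑carbonyl)‑4‑hydroxypyrrolidine‑2‑carboxylate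
Conditions: Et3N (2.5 equiv), MeCN, rt → 50 °C
Reagents that add atoms: 1 is the acyl donor, O=C(c1cc(Br)c(Br)[nH]1)C(Cl)(Cl)Cl (CCl3 leaves as CHCl3)
Why: Haloform‑type N‑acylation; the secondary amine is far more nucleophilic than the secondary OH, and the stereocentres are untouched.

**Step 2**
Reactants: 3; 4, tert‑butyl(chloro)diphenylsilane (TBDPSCl)
Product: 5, methyl (2S,4R)‑4‑[(tert‑butyldiphenylsilyl)oxy]‑1‑(4,5‑dibromo‑1H‑pyrrole‑2‑carbonyl)pyrrolidine‑2‑carboxylate
Conditions: TBDPSCl, imidazole, DMF, rt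
Reagents that add atoms: TBDPSCl, CC(C)(C)[Si](Cl)(c1ccccc1)c1ccccc1
Why: Standard O‑silylation; it installs the bulky group that will shield one face of the later enamide, and the pyrrole N–H is not silylated under these conditions.

**Step 3**
Reactants: 5
Product: 6, (4,5‑dibromo‑1H‑pyrrol‑2‑yl)[(2S,4R)‑4‑(TBDPS‑oxy)‑2‑(hydroxymethyl)pyrrolidin‑1‑yl]methanone
Conditions: LiBH4, THF, 0 °C → rt
Reagents that add atoms: none
Why: Chemoselective ester reduction; LiBH4 leaves the tertiary amide, the aryl bromides and the silyl ether intact.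

**Step 4**
Reactants: 6
Product: 7, tricyclic hemiaminal: (10S,12R)‑2,3‑dibromo‑6‑hydroxy‑12‑(TBDPS‑oxy)‑6,10,11,12,13‑pentahydro‑dipyrrolo[1,2‑a:1′,2′‑d]pyrazin‑15‑one (C6 epimers are inconsequential)
Conditions: Dess–Martin periodinane, NaHCO3, CH2Cl2, rt
Reagents that add atoms: none
Why: Alcohol oxidation gives the prolinal, which is trapped spontaneously by the pyrrole N–H as a six‑membered cyclic hemiaminal (ring B).

**Step 5**
Reactants: 7
Product: 8, (12R)‑2,3‑dibromo‑12‑(TBDPS‑oxy)‑C6=C10 tricyclic enamide (11,12,13‑trihydro‑dipyrrolo[1,2‑a:1′,2′‑d]pyrazin‑15‑one)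
Conditions: MsCl, Et3N, CH2Cl2, 0 °C → rt
Reagents that add atoms: none
Why: Mesylation/elimination of the hemiaminal gives the conjugated bis‑N‑substituted enamide; the former proline α‑centre becomes sp2, leaving C12 (R) as the only stereocentre.

**Step 6** (reagent preparation, off the main line)
Reactants: 9, ethyl N‑hydroxycarbamate; 10, p‑toluenesulfonyl chloride
Product: 11, ethyl N‑(tosyloxy)carbamate
Conditions: Et3N, Et2O, 0 °C
Reagents that add atoms: TsCl, Cc1ccc(cc1)S(Cl)(=O)=O
Why: Simple O‑sulfonylation of the hydroxamate oxygen gives the nitrenoid precursor.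

**Step 7**
Reactants: 8; 11 (2 equiv incorporated, 3 equiv used)
Product: 12, (6S,10S,12R)‑N7‑ethoxycarbonyl‑N9‑tosyloxy‑12‑(TBDPS‑oxy)dibromophakellstatin. The 10S descriptor reflects only the N–O priority change; the geometry is that of the target. The N7/N9 assignment is mechanistic and inconsequential, because both groups are removed in step 8.
Conditions: 11, CaO (excess), CH2Cl2, rt; chromatographic removal of the minor diastereomer
Reagents that add atoms: ethyl N‑(tosyloxy)carbamate ×2, CCOC(=O)NOS(=O)(=O)c1ccc(C)cc1 (one loses TsO⁻, the other loses EtOH)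
Why: Three‑component imidazolidinone annulation: the electrophilic N‑ethoxycarbonyl nitrenoid aminates C6, a second carbamate anion captures the C10 N‑acyliminium ion, and ring closure expels ethoxide. The cis fusion is enforced by the five‑membered ring and the nitrogens add to the face anti to the C12 OTBDPS group, which sets C6 and C10.

**Step 8**
Reactants: 12
Product: 13, (6S,10R,12R)‑12‑(TBDPS‑oxy)dibromophakellstatin
Conditions: SmI2 (6 equiv), THF, rt; then K2CO3, MeOH, rt
Reagents that add atoms: none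
Why: Single‑electron reductive N–O cleavage removes the tosyloxy group, and the imide‑type N‑CO2Et is cleaved by methanolysis; the aryl bromides survive SmI2 in the absence of HMPA.

**Step 9**
Reactants: 13
Product: 14, (6S,10R,12R)‑12‑hydroxydibromophakellstatin
Conditions: TBAF, AcOH, THF, rt
Reagents that add atoms: none
Why: Buffered fluoride desilylation; the aminal centres are stable to these conditions.

**Step 10**
Reactants: 14; 15, O‑phenyl chlorothionoformate
Product: 16, (6S,10R,12R)‑12‑O‑(phenoxythiocarbonyl)dibromophakellstatin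
Conditions: PhOC(S)Cl, DMAP, pyridine, CH2Cl2/MeCN, 0 °C → rt
Reagents that add atoms: O‑phenyl chlorothionoformate, S=C(Cl)Oc1ccccc1
Why: DMAP‑catalysed O‑thioacylation of the secondary alcohol; the weakly nucleophilic urea N–H groups do not compete.

**Step 11**
Reactants: 16
Product: 17, (6S,10R)‑dibromophakellstatin (target)
Conditions: Bu3SnH (1.3 equiv, slow addition), AIBN (cat.), 1,4‑dioxane/toluene, 80 °C
Reagents that add atoms: none
Why: Barton–McCombie deoxygenation; stannyl radical addition to C=S is much faster than Br abstraction from the pyrrole, and removing the C12 oxygen leaves only the C6/C10 stereocentres, which are not touched.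

## Compound list

1 | 2,2,2‑trichloro‑1‑(4,5‑dibromo‑1H‑pyrrol‑2‑yl)ethanone | O=C(c1cc(Br)c(Br)[nH]1)C(Cl)(Cl)Cl | starting material
2 | trans‑4‑hydroxy‑L‑proline methyl ester hydrochloride | Cl.COC(=O)[C@@H]1C[C@@H](O)CN1 | starting material
3 | methyl (2S,4R)‑1‑(4,5‑dibromopyrrole‑2‑carbonyl)‑4‑hydroxyprolinate | COC(=O)[C@@H]1C[C@@H](O)CN1C(=O)c1cc(Br)c(Br)[nH]1 | intermediate
4 | TBDPSCl | CC(C)(C)[Si](Cl)(c1ccccc1)c1ccccc1 | starting material (reagent)
5 | TBDPS ether of 3 | COC(=O)[C@@H]1C[C@@H](O[Si](c2ccccc2)(c2ccccc2)C(C)(C)C)CN1C(=O)c1cc(Br)c(Br)[nH]1 | intermediate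
6 | N‑acyl (2S,4R)‑4‑(TBDPS‑oxy)prolinol | OC[C@@H]1C[C@@H](O[Si](c2ccccc2)(c2ccccc2)C(C)(C)C)CN1C(=O)c1cc(Br)c(Br)[nH]1 | intermediate
7 | tricyclic C6 hemiaminal (10S,12R) | OC1[C@@H]2C[C@@H](O[Si](c3ccccc3)(c3ccccc3)C(C)(C)C)CN2C(=O)c2cc(Br)c(Br)n12 | intermediate
8 | (12R)‑tricyclic enamide | Brc1cc2C(=O)N3C[C@H](O[Si](c4ccccc4)(c4ccccc4)C(C)(C)C)CC3=Cn2c1Br | intermediate
9 | ethyl N‑hydroxycarbamate | CCOC(=O)NO | starting material
10 | p‑toluenesulfonyl chloride | Cc1ccc(cc1)S(Cl)(=O)=O | starting material (reagent)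
11 | ethyl N‑(tosyloxy)carbamate | CCOC(=O)NOS(=O)(=O)c1ccc(C)cc1 | intermediate (reagent)
12 | (6S,10S,12R)‑N7‑CO2Et‑N9‑OTs‑12‑OTBDPS‑dibromophakellstatin | O=C1N(C(=O)OCC)[C@H]2n3c(cc(Br)c3Br)C(=O)N3C[C@H](O[Si](c4ccccc4)(c4ccccc4)C(C)(C)C)C[C@]23N1OS(=O)(=O)c1ccc(C)cc1 | intermediate
13 | (6S,10R,12R)‑12‑OTBDPS‑dibromophakellstatin | O=C1N[C@H]2n3c(cc(Br)c3Br)C(=O)N3C[C@H](O[Si](c4ccccc4)(c4ccccc4)C(C)(C)C)C[C@]23N1 | intermediate
14 | (6S,10R,12R)‑12‑hydroxydibromophakellstatin | O=C1N[C@H]2n3c(cc(Br)c3Br)C(=O)N3C[C@H](O)C[C@]23N1 | intermediate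
15 | O‑phenyl chlorothionoformate | S=C(Cl)Oc1ccccc1 | starting material (reagent)
16 | 12‑O‑phenoxythiocarbonyl derivative of 14 | O=C1N[C@H]2n3c(cc(Br)c3Br)C(=O)N3C[C@H](OC(=S)Oc4ccccc4)C[C@]23N1 | intermediate
17 | (6S,10R)‑dibromophakellstatin | O=C1N[C@H]2n3c(cc(Br)c3Br)C(=O)N3CCC[C@]23N1 | target

## Summary

**Total steps:** 11 (10 on the main line plus the one‑step preparation of reagent 11).
**Longest linear sequence:** 10 steps (2 → 17).

**Steps most likely to fail, with fallbacks:**

1. **Step 7 (three‑component annulation):** the yield is likely to be moderate and the facial selectivity is uncertain. A poor dr still gives enantiopure material, because the C12 centre makes the isomers separable diastereomers. Fallback: dihydroxylate 8 (OsO4/NMO, anti to OTBDPS) to the cis‑6,10‑diol (a bis‑hemiaminal) and condense it with urea under acid (double N‑acyliminium substitution) to build the cyclic urea stepwise.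
2. **Step 11 (deoxygenation in the presence of two pyrrole C–Br bonds):** competing debromination is the main risk. Fallback: use excess Bu3SnH to reduce fully to (6S,10R)‑phakellstatin, then reinstall both bromines with NBS (2 equiv, THF), which brominates the 2‑acylpyrrole at C2/C3.
3. **Step 5 (dehydration to the β‑silyloxy enamide):** double‑bond migration and loss of silanol could aromatise the pyrrolidine ring. Fallback: drop substrate control. Make the unsubstituted enamide from L‑prolinol (acylation, oxidation, MsCl/Et3N), annulate and deprotect to the racemate (5 steps), and resolve by preparative chiral HPLC.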